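The earlier runs and the new flask are simulated on assumed constants, noise included.

**Two clocks.** Time came first: the green flask, the one asked about, receives its reagent in portions, so I set the interval between portions against the time a portion takes to react.

| flask | starting material | reagent | free catalyst | remark | time |
|---|---|---|---|---|---|
| green | 1.5 M | 1.42 M (in portions, 3) | 1.1 mM | the very flask that is asked about, followed so far; portions every 2.0 min |  |
| grey | 1.5 M | 0.95 M (in portions, 3) | 1.1 mM | run made earlier; portions every 2.0 min |  |
| flask | 1.5 M | 1.42 M (in portions, 3) | 1.1 mM | the portions of reagent follow each other after 2.0 min, the first at the start | 6.0 min |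

| green: time / s | green: target / % | grey: time / min | grey: target / % |
|---|---|---|---|
| 20.0 | 10.9 | 0.500 | 8.3 |
| 40.0 | 16.7 | 0.833 | 13.1 |
| 50.0 | 19.5 | 1.33 | 15.2 |
| 80.0 | 25.2 | 2.00 | 20.8 |
| 90.0 | 25.8 | 4.00 | 39.7 |
| 120 | 28.4 | 6.00 | 59.6 |

(scatter of a reading: 1 percentage point)

- a reading or a percentage of target counts all its forms, free or not

* amount of target in percent of the starting material charged, at 40 s, 2.0 min and 6.0 min

**Second clock.** The first portion of the green flask can give 31.6 % of the starting material charged. Treating that as a first-order lag towards this ceiling, the reading of 19.5 % at 50.0 s gave 52.0 s, the time constant of a portion. The grey run has a smaller portion, 21.1 %, yet its reading at 0.833 min gave 51.6 s. So, as far as these two scattered readings show, the time constant did not follow the size of the portion, and I took the reagent as pseudo-first-order.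

**The ratio.** The interval 2.0 min holds 2.31 time constants, so I reckoned that each portion would keep 9.93 % of itself over one interval. Adding the rests of the portions, I expected 3.67 % of the whole reagent charge left at 6.0 min.

**My reckoning.** Holding the time constant steady, I committed to 17.0 % at 40 s, 28.5 % at 2.0 min and 91.2 % at 6.0 min. The forecast said 17 %, 28.5 % and 85 %, its last figure lower than mine, with the third portion running “with little starting material left”.

**Result.** The flask gave 16.2 %, 28.2 % and 88.7 %.

    starting material + target ⇌ idle adduct, settled at all times (K = 0.140 M⁻¹)
    reagent + catalyst intermediate A ⇌ catalyst intermediate B (K = 2.90 M⁻¹, k = 18.0 M⁻¹ s⁻¹)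
    catalyst intermediate B → free catalyst + target (k = 1600 s⁻¹)
    starting material + free catalyst → catalyst intermediate A (k = 47.0 M⁻¹ s⁻¹)

**Last portion.** The flask held 6.3 % of its reagent at 6.0 min, more than my 3.67 %, and its target stood below the cap of 94.7 %. Dosing the reagent and reading at this time acted together in keeping the target there: charging the reagent at once gave 94.4 %, and reading ten times later gave 94.7 %. For a flask with twice the starting material and all else unchanged, the same time constant gives 45.6 % of its starting material at 6.0 min, and that run gave 45.5 %.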